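**Retrosynthetic overview**

1. Feature: ring A (C4a, C5, C6, C7, C8, C8a) is a phloroglucinol with oxygen on C5, C7 and C8a (O1) and geranyl on C6, fused to the pyranone at C4a–C8a. Read as C4–C4a–C8a–C8–C7–C6–C5 it is a 1,3,5-tricarbonyl chain that ends in an ester carbon and folds back onto C4a.
2. Target ⇒ its 3'-MOM ether ⇒ (C4a–C5, Claisen cyclisation and aromatisation) a β-keto ester side chain on C6 of an (S)-2-aryl-2,3-dihydro-4H-pyran-4-one. Ring A is formed last.
3. Dihydropyranone keto ester ⇒ (O1–C8a, cyclodehydration) open-chain (9S)-9-silyloxy-3,5,7-triketo ester. The pyranone ring is formed first.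
4. Triketo ester ⇒ (C4–C4a, polyanion acylation) methyl 2-geranyl-3,5-dioxohexanoate + (S)-β-silyloxy Weinreb amide. The diketo ester ⇒ methyl acetoacetate + geranyl bromide + an acetyl donor.
5. Weinreb amide ⇒ aryl β-keto ester by asymmetric transfer hydrogenation (sets C2) ⇒ 3-hydroxy-4-methoxyacetophenone.

Key step: step 10

Remark: the geranyl-bearing α-carbon of the keto esters is configurationally labile, so these compounds are carried as mixtures of epimers and keto–enol tautomers (SMILES show the keto form with no descriptor there), and the centre disappears when ring A aromatises; flavanone numbering (O1, C2–C4, C4a, C5–C8, C8a) is used for chain atoms throughout.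

**Route**

Step 1
Reactants: 1 3-hydroxy-4-methoxyacetophenone
Product: 2 1-[4-methoxy-3-(methoxymethoxy)phenyl]ethan-1-one
Conditions: MOMCl, i-Pr2NEt, CH2Cl2, 0 °C → rt
Reagents that add atoms: chloromethyl methyl ether, COCCl
Why: Williamson-type O-alkylation of the phenol with MOMCl masks the only acidic OH before the enolate and polyanion steps, and the methyl ketone does not react under amine base.

Step 2
Reactants: 2 1-[4-methoxy-3-(methoxymethoxy)phenyl]ethan-1-one
Product: 3 methyl 3-[4-methoxy-3-(methoxymethoxy)phenyl]-3-oxopropanoate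
Conditions: NaH (2.5 equiv), (MeO)2CO, THF, reflux; AcOH
Reagents that add atoms: dimethyl carbonate, COC(=O)OC
Why: Claisen-type C-methoxycarbonylation of the methyl ketone enolate with dimethyl carbonate is pulled to completion by deprotonation of the β-keto ester formed, and the MOM ether is inert to NaH.

Step 3
Reactants: 3 methyl 3-[4-methoxy-3-(methoxymethoxy)phenyl]-3-oxopropanoate
Product: 4 methyl (3S)-3-hydroxy-3-[4-methoxy-3-(methoxymethoxy)phenyl]propanoate
Conditions: RuCl[(S,S)-TsDPEN](p-cymene) (1 mol %), HCO2H–Et3N (5:2), 40 °C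
Reagents that add atoms: none
Why: Noyori–Ikariya asymmetric transfer hydrogenation of an aryl ketone, in which the (S,S)-TsDPEN–Ru hydride holds the aryl group against the η6-arene and delivers hydride to the Re face as it does for acetophenones, which should set the (S)-carbinol that becomes C2.

Step 4
Reactants: 4 methyl (3S)-3-hydroxy-3-[4-methoxy-3-(methoxymethoxy)phenyl]propanoate
Product: 5 (3S)-3-hydroxy-N-methoxy-3-[4-methoxy-3-(methoxymethoxy)phenyl]-N-methylpropanamide
Conditions: MeNH(OMe)·HCl, i-PrMgCl (3.1 equiv), THF, −20 → 0 °C; aq. NH4Cl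
Reagents that add atoms: N,O-dimethylhydroxylamine hydrochloride, CNOC.Cl
Why: Aminolysis of the methyl ester by the chloromagnesium amide of N,O-dimethylhydroxylamine (Weinreb amide formation) proceeds with the carbinol held as its magnesium alkoxide and does not touch the stereocentre.

Step 5
Reactants: 5 (3S)-3-hydroxy-N-methoxy-3-[4-methoxy-3-(methoxymethoxy)phenyl]-N-methylpropanamide
Product: 6 (3S)-3-[tert-butyl(dimethyl)silyl]oxy-N-methoxy-3-[4-methoxy-3-(methoxymethoxy)phenyl]-N-methylpropanamide
Conditions: TBSCl, imidazole, DMF, rt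
Reagents that add atoms: tert-butyldimethylsilyl chloride, CC(C)(C)[Si](C)(C)Cl
Why: Silylation of the secondary benzylic alcohol removes the alkoxide that would otherwise consume polyanion or undergo retro-aldol cleavage in step 8.

Step 6
Reactants: 7 methyl acetoacetate; 8 geranyl bromide
Product: 9 methyl (4E)-2-acetyl-5,9-dimethyldeca-4,8-dienoate (methyl 2-geranylacetoacetate)
Conditions: NaH (1.0 equiv), 7 (1.2 equiv), THF, 0 °C; 8, rt
Reagents that add atoms: none
Why: Acetoacetic ester alkylation (SN2 of the sodium enolate on a primary allylic bromide) puts geranyl on the carbon that becomes C6 of ring A and keeps the (E)-alkene.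

Step 7
Reactants: 9 methyl (4E)-2-acetyl-5,9-dimethyldeca-4,8-dienoate
Product: 10 methyl (4E)-5,9-dimethyl-2-(3-oxobutanoyl)deca-4,8-dienoate (methyl 2-geranyl-3,5-dioxohexanoate)
Conditions: LDA (2.2 equiv), THF, −78 → 0 °C; MeC(O)N(OMe)Me, −78 → 0 °C; aq. NH4Cl
Reagents that add atoms: N-methoxy-N-methylacetamide, CC(=O)N(C)OC
Why: γ-Acylation of a β-keto ester dianion (the more basic terminal carbanion reacts) by a Weinreb amide, whose tetrahedral adduct survives until work-up so that the acidic diketo ester cannot quench unreacted dianion.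

Step 8
Reactants: 10 methyl 2-geranyl-3,5-dioxohexanoate; 6 (3S)-silyloxy Weinreb amide
Product: 11 methyl (9S)-9-[tert-butyl(dimethyl)silyl]oxy-2-geranyl-9-[4-methoxy-3-(methoxymethoxy)phenyl]-3,5,7-trioxononanoate
Conditions: 10 (1.3 equiv), LDA (4.1 equiv), THF, −78 → 0 °C; 6 (1.0 equiv), −78 → −20 °C; AcOH, −78 °C
Reagents that add atoms: none
Why: Claisen-type acylation of the terminal carbanion of a β,δ-diketo ester trianion by a Weinreb amide forms the C4–C4a bond, with the chelated tetrahedral adduct holding back the new ketone until the quench and the stereocentre remote from the reacting carbonyl.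

Step 9
Reactants: 11 methyl (9S)-9-silyloxy-2-geranyl-9-aryl-3,5,7-trioxononanoate
Product: 14 methyl 2-geranyl-4-[(2S)-2-(4-methoxy-3-(methoxymethoxy)phenyl)-4-oxo-3,4-dihydro-2H-pyran-6-yl]-3-oxobutanoate, via hydroxy triketo ester 12 (not isolated), via cyclic hemiketal 13 (not isolated)
Conditions: 48% aq. HF, MeCN, 0 °C → rt; aq. NaHCO3
Reagents that add atoms: none
Why: Acidic desilylation frees the δ-hydroxyl, which adds to the ketone that becomes C8a and the six-membered hemiketal loses water to the conjugated vinylogous ester (cyclodehydration of a δ-hydroxy-β-diketone to a 2,3-dihydro-4H-pyran-4-one); the C–O bond at the stereocentre is never broken, so (S) is retained, and aqueous HF should spare the aryl MOM acetal.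

Step 10
Reactants: 14 methyl 2-geranyl-4-[(2S)-2-(4-methoxy-3-(methoxymethoxy)phenyl)-4-oxo-3,4-dihydro-2H-pyran-6-yl]-3-oxobutanoate
Product: 16 (2S)-6-geranyl-5,7-dihydroxy-4'-methoxy-3'-(methoxymethoxy)flavanone, via cyclohexenedione tautomer 15 (not isolated)
Conditions: LiOt-Bu (1.2 equiv), THF (0.02 M), −20 °C → rt; AcOH, 0 °C
Reagents that add atoms: none
Why: Proposed new method: one equivalent of alkoxide removes a side-chain proton of 14; in the tautomer deprotonated at C8 the charge is spread over O7, C8, C4a and O4 (dienolate O4–C4=C4a–C8a=C8), C4a is the only nucleophilic atom that can reach the ester carbon through an unstrained ring, so it adds, methoxide leaves and the cyclohexenedione 15 enolises twice to the phloroglucinol 16, which takes up the methoxide set free so that no base is left to enolise C3. The closest known reaction is the Claisen-mode (Dieckmann-type) cyclisation of open-chain 3,5,7-triketo esters to acylphloroglucinols; the dienolate of a 2,3-dihydro-4H-pyran-4-one as the carbon nucleophile is, as far as is known, not documented. Ring A closes by 6-exo-trig attack on the ester carbonyl, with the C8a=C8 bond of the dienolate inside the new ring and the reacting enolate bond C4=C4a outside it (enolexo). No stereocentre is formed: C2 is only carried through, and both epimers at the geranyl carbon and all tautomers converge once C6 is aromatic. The step needs C-acylation at C4a to beat O-acylation, aldol closure, retro-Claisen cleavage and E1cB opening of C2–O1: O-acylation would need a four- or eight-membered ring, the aldol of the C6 enolate onto C4 is reversible and cannot aromatise because C6 carries geranyl, and once the side chain is deprotonated O4 is already an enolate oxygen, so C3–H is not acidic toward one equivalent of a weak alkoxide. The connectivity of the chain places geranyl on C6 between the two hydroxyls, so an 8-geranyl isomer cannot form.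

Step 11
Reactants: 16 (2S)-6-geranyl-5,7-dihydroxy-4'-methoxy-3'-(methoxymethoxy)flavanone
Product: 17 (2S)-6-geranyl-5,7,3'-trihydroxy-4'-methoxyflavanone (CNP0264411.1)
Conditions: HCl (ca. 1 M), MeOH–THF, rt (to 40 °C if slow)
Reagents that add atoms: none
Why: Acid-catalysed acetal exchange with methanol (MOM cleavage) frees the 3'-phenol as dimethoxymethane, and dilute acid near room temperature is chosen to spare the geranyl alkenes and the benzylic C2–O1 bond.

**Compound list**

1 | 3-hydroxy-4-methoxyacetophenone | CC(=O)c1ccc(OC)c(O)c1 | starting material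
2 | 1-[4-methoxy-3-(methoxymethoxy)phenyl]ethan-1-one | CC(=O)c1ccc(OC)c(OCOC)c1 | intermediate
3 | methyl 3-[4-methoxy-3-(methoxymethoxy)phenyl]-3-oxopropanoate | COC(=O)CC(=O)c1ccc(OC)c(OCOC)c1 | intermediate
4 | methyl (3S)-3-hydroxy-3-[4-methoxy-3-(methoxymethoxy)phenyl]propanoate | COc1ccc([C@@H](O)CC(=O)OC)cc1OCOC | intermediate
5 | (3S)-3-hydroxy-N-methoxy-3-[4-methoxy-3-(methoxymethoxy)phenyl]-N-methylpropanamide | COc1ccc([C@@H](O)CC(=O)N(C)OC)cc1OCOC | intermediate
6 | (3S)-3-[tert-butyl(dimethyl)silyl]oxy-N-methoxy-3-[4-methoxy-3-(methoxymethoxy)phenyl]-N-methylpropanamide | COc1ccc([C@@H](O[Si](C)(C)C(C)(C)C)CC(=O)N(C)OC)cc1OCOC | intermediate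
7 | methyl acetoacetate | COC(=O)CC(C)=O | starting material
8 | geranyl bromide, (2E)-1-bromo-3,7-dimethylocta-2,6-diene | CC(C)=CCC/C(C)=C/CBr | starting material
9 | methyl (4E)-2-acetyl-5,9-dimethyldeca-4,8-dienoate (methyl 2-geranylacetoacetate, racemic at C2) | COC(=O)C(C/C=C(\C)CCC=C(C)C)C(C)=O | intermediate
10 | methyl (4E)-5,9-dimethyl-2-(3-oxobutanoyl)deca-4,8-dienoate (methyl 2-geranyl-3,5-dioxohexanoate) | COC(=O)C(C/C=C(\C)CCC=C(C)C)C(=O)CC(C)=O | intermediate
11 | methyl (9S)-9-[tert-butyl(dimethyl)silyl]oxy-2-geranyl-9-[4-methoxy-3-(methoxymethoxy)phenyl]-3,5,7-trioxononanoate | COc1ccc([C@@H](O[Si](C)(C)C(C)(C)C)CC(=O)CC(=O)CC(=O)C(C/C=C(\C)CCC=C(C)C)C(=O)OC)cc1OCOC | intermediate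
12 | methyl (9S)-2-geranyl-9-hydroxy-9-[4-methoxy-3-(methoxymethoxy)phenyl]-3,5,7-trioxononanoate | COc1ccc([C@@H](O)CC(=O)CC(=O)CC(=O)C(C/C=C(\C)CCC=C(C)C)C(=O)OC)cc1OCOC | intermediate
13 | methyl 2-geranyl-4-[(6S)-2-hydroxy-6-[4-methoxy-3-(methoxymethoxy)phenyl]-4-oxooxan-2-yl]-3-oxobutanoate (cyclic hemiketal) | COc1ccc([C@@H]2CC(=O)CC(O)(CC(=O)C(C/C=C(\C)CCC=C(C)C)C(=O)OC)O2)cc1OCOC | intermediate
14 | methyl 2-geranyl-4-[(2S)-2-(4-methoxy-3-(methoxymethoxy)phenyl)-4-oxo-3,4-dihydro-2H-pyran-6-yl]-3-oxobutanoate | COc1ccc([C@@H]2CC(=O)C=C(CC(=O)C(C/C=C(\C)CCC=C(C)C)C(=O)OC)O2)cc1OCOC | intermediate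
15 | (2S)-6-geranyl-2-[4-methoxy-3-(methoxymethoxy)phenyl]-2,3-dihydro-4H-chromene-4,5,7(4aH,6H)-trione (cyclohexenedione tautomer) | COc1ccc([C@@H]2CC(=O)C3C(=O)C(C/C=C(\C)CCC=C(C)C)C(=O)C=C3O2)cc1OCOC | intermediate
16 | (2S)-6-geranyl-5,7-dihydroxy-4'-methoxy-3'-(methoxymethoxy)flavanone | COc1ccc([C@@H]2CC(=O)c3c(cc(O)c(C/C=C(\C)CCC=C(C)C)c3O)O2)cc1OCOC | intermediate
17 | (2S)-6-geranyl-5,7,3'-trihydroxy-4'-methoxyflavanone (CNP0264411.1) | COc1ccc([C@@H]2CC(=O)c3c(cc(O)c(C/C=C(\C)CCC=C(C)C)c3O)O2)cc1O | target

**Totals**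

Total step count: 11.
Longest linear sequence: 9 steps (steps 1–5 and 8–11); steps 6 and 7 form the second branch, which joins at step 8.

**Steps most likely to fail, with fallbacks**

1. Step 10 (carries the label).
What may go wrong: the delocalised mono-anion may be too weak a nucleophile for the α-branched ester, so the cyclisation stalls. If more base or heat is then used, the keto ester end is fully enolised and the ester stops being electrophilic. The alkoxide set free may cleave the β-keto ester by retro-Claisen attack at C7. Enolisation at C3 may open and reclose the C2–O1 bond (E1cB) and erode the stereocentre of 14 or 16.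
Fallback (known chemistry, ring A before the heterocycle): set out from 3 and reduce it as in step 3 but with the (R,R)-catalyst to the (R)-hydroxy ester F1. Steps 4 and 5 applied to F1 give the (R)-Weinreb amide F2 and its silyl ether F3. Coupling of F3 with the trianion of 10 as in step 8 gives the (9R)-triketo ester F4. F4 is cyclised while still open-chain with Mg(OMe)2 in MeOH to the 3-geranyl-acylphloroglucinol F5. This is the Claisen-mode cyclisation of a 3,5,7-triketo ester, and the competing aldol mode is blocked by the geranyl group on C2. Buffered TBAF gives the (R)-β-hydroxy dihydrochalcone F6. An intramolecular Mitsunobu etherification (PPh3, DIAD, high dilution, 0 °C) then closes O1–C2 with inversion, (R) to (S), and returns to 16. The cost is that the ring can also close through the hydroxyl next to geranyl, so the 8-geranyl isomer is to be expected and must be separated.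

2. Step 8.
What may go wrong: proton transfer instead of addition. The trianion deprotonates the α-CH2 of the Weinreb amide, which then loses silanolate to give the cinnamoyl amide. Incomplete trianion formation would lead to reaction at the central carbons or on oxygen.
Fallback (aldol then oxidation instead of acylation): set out from 6 and reduce it with DIBAL-H (THF, −78 °C) to the (S)-β-silyloxy aldehyde F7. The trianion of 10 should add to this aldehyde at −78 °C, with no tetrahedral intermediate to hold, giving the 7-hydroxy diketo ester F8 as a mixture at the new carbinol. Dess–Martin oxidation of that carbinol returns to 11.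

3. Step 11.
What may go wrong: acid-promoted addition of the 5- or 7-hydroxyl to the nearer geranyl alkene (chroman formation), further cation–olefin reactions of the diene, and slow loss of configuration at C2 through acid-catalysed opening of the benzylic C2–O1 bond.
Fallback (change the order of events): set out from 14, where no phenol flanks the geranyl group. Methanolic HCl removes the MOM group there to give the free 3'-phenol F9. The cyclisation of step 10 is then run on F9 with 2.3 equiv of LiOt-Bu, the remote phenoxide being a spectator, and gives 17 directly, so that no acid meets the geranyl-phloroglucinol.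

**Further compounds**

F1 | step 10 | methyl (3R)-3-hydroxy-3-[4-methoxy-3-(methoxymethoxy)phenyl]propanoate | COc1ccc([C@H](O)CC(=O)OC)cc1OCOC
F2 | step 10 | (3R)-3-hydroxy-N-methoxy-3-[4-methoxy-3-(methoxymethoxy)phenyl]-N-methylpropanamide | COc1ccc([C@H](O)CC(=O)N(C)OC)cc1OCOC
F3 | step 10 | (3R)-3-[tert-butyl(dimethyl)silyl]oxy-N-methoxy-3-[4-methoxy-3-(methoxymethoxy)phenyl]-N-methylpropanamide | COc1ccc([C@H](O[Si](C)(C)C(C)(C)C)CC(=O)N(C)OC)cc1OCOC
F4 | step 10 | methyl (9R)-9-[tert-butyl(dimethyl)silyl]oxy-2-geranyl-9-[4-methoxy-3-(methoxymethoxy)phenyl]-3,5,7-trioxononanoate | COc1ccc([C@H](O[Si](C)(C)C(C)(C)C)CC(=O)CC(=O)CC(=O)C(C/C=C(\C)CCC=C(C)C)C(=O)OC)cc1OCOC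
F5 | step 10 | (3R)-3-[tert-butyl(dimethyl)silyl]oxy-1-(3-geranyl-2,4,6-trihydroxyphenyl)-3-[4-methoxy-3-(methoxymethoxy)phenyl]propan-1-one | COc1ccc([C@H](O[Si](C)(C)C(C)(C)C)CC(=O)c2c(O)cc(O)c(C/C=C(\C)CCC=C(C)C)c2O)cc1OCOC
F6 | step 10 | (3R)-1-(3-geranyl-2,4,6-trihydroxyphenyl)-3-hydroxy-3-[4-methoxy-3-(methoxymethoxy)phenyl]propan-1-one | COc1ccc([C@H](O)CC(=O)c2c(O)cc(O)c(C/C=C(\C)CCC=C(C)C)c2O)cc1OCOC
F7 | step 8 | (3S)-3-[tert-butyl(dimethyl)silyl]oxy-3-[4-methoxy-3-(methoxymethoxy)phenyl]propanal | COc1ccc([C@@H](O[Si](C)(C)C(C)(C)C)CC=O)cc1OCOC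
F8 | step 8 | methyl (9S)-9-[tert-butyl(dimethyl)silyl]oxy-2-geranyl-7-hydroxy-9-[4-methoxy-3-(methoxymethoxy)phenyl]-3,5-dioxononanoate | COc1ccc([C@@H](O[Si](C)(C)C(C)(C)C)CC(O)CC(=O)CC(=O)C(C/C=C(\C)CCC=C(C)C)C(=O)OC)cc1OCOC
F9 | step 11 | methyl 2-geranyl-4-[(2S)-2-(3-hydroxy-4-methoxyphenyl)-4-oxo-3,4-dihydro-2H-pyran-6-yl]-3-oxobutanoate | COc1ccc([C@@H]2CC(=O)C=C(CC(=O)C(C/C=C(\C)CCC=C(C)C)C(=O)OC)O2)cc1O
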